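**Strategy.** The target is C2-symmetric: a twofold axis passes through the C3–C3'' bond joining two identical (2R,3R)-flavanone units, and C3 and C3'' are both α-carbons of ring C ketones. That bond is therefore made by oxidative homodimerisation of one chiral enol silane. In a single pot, rhodium-catalysed asymmetric arylation of achiral 5,7-bis(benzyloxy)chromone sets C2 and gives the 4-silyloxy-2H-chromene, which (NH4)2Ce(NO3)6 couples C3 to C3''; two chromones and two aryl groups are thus united. The C3 configuration formed there is irrelevant: double enolisation and kinetic protonation reset C3 and C3'' to the cis arrangement, so every C3 epimer converges. Hydrogenolysis then frees the phenols.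

Key step: step 2

Assumption: 5,7-dihydroxychromone (1) is bought as a catalogue compound; locants follow flavanone numbering, with double primes for the second unit and ring C for the pyranone ring.

**Step 1**
Reactants: 1 5,7-dihydroxychromone; 2 benzyl bromide
Product: 3 5,7-bis(benzyloxy)chromone
Conditions: BnBr, K2CO3, DMF, 70 °C
Reagents that add atoms: benzyl bromide (2), BrCc1ccccc1
Why: Williamson etherification of both phenols, the hydrogen-bonded 5-OH needing the warm polar medium, should proceed cleanly because K2CO3 attacks no other site of the chromone.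

**Step 2**
Reactants: 3 5,7-bis(benzyloxy)chromone; 4 4-methoxyphenylmagnesium bromide; 5 chlorotrimethylsilane
Product: 7 (2R,3S,2''R,3''S)-5,7,5'',7''-tetrakis(benzyloxy)-4',4'''-dimethoxy-3,3''-biflavanone (2,3-trans in both rings), via enol silane 6 (not isolated)
Conditions: 4, ZnCl2, THF, 0 °C; then 3, Me3SiCl, [RhCl((R)-BINAP)]2 (cat.), THF, 20 °C; solvent exchange to MeCN; (NH4)2Ce(NO3)6, NaHCO3, −20 °C
Reagents that add atoms: 4-methoxyphenylmagnesium bromide (4), COc1ccc([Mg]Br)cc1; chlorotrimethylsilane (5), C[Si](C)(C)Cl (its silyl group stands in 6 only and is lost on oxidation)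
Why: Transmetalation of the arylzinc chloride to monovalent rhodium gives an aryl–rhodium species that adds across C2=C3 of chromone 3 on the face chosen by (R)-BINAP, and Me3SiCl traps the resulting oxa-π-allyl rhodium as enol silane 6, so that no free enolate (which could open ring C by β-elimination) is present; one-electron oxidation of 6 by tetravalent cerium then gives a C3-centred α-keto radical that adds to C3 of a second molecule of 6, and a second oxidation with loss of both silyl groups gives 1,4-diketone 7. The closest known reaction types are the rhodium-catalysed asymmetric 1,4-arylation of heterocyclic enones with arylzinc chlorides and Me3SiCl, and the cerium-mediated oxidative dimerisation of silyl enol ethers of cyclic aryl ketones. No ring is closed. C2 and C2'' are set by the catalyst (the ligand enantiomer that gives 2R is used; (R)-BINAP is expected from the usual model for cyclic enones), while C3 and C3'' are set by the substrate, each new bond forming anti to the neighbouring 2-aryl group (trans,trans). The step needs enantioface selectivity at C2 and C3–C3 coupling in preference to dehydrogenation of 6 to the flavone; the first rests on the ligand, the second on low temperature, the buffer and a high concentration of 6, and diastereoselectivity at C3 is not needed because step 3 erases these centres. Because two enantioenriched units are joined, most of the minor enantiomer should end in a separable heterochiral (2R,2''S) diastereomer, so 7 should be of higher enantiopurity than 6.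

**Step 3**
Reactants: 7 (2R,3S,2''R,3''S)-5,7,5'',7''-tetrakis(benzyloxy)-4',4'''-dimethoxy-3,3''-biflavanone
Product: 9 (2R,3R,2''R,3''R)-5,7,5'',7''-tetrakis(benzyloxy)-4',4'''-dimethoxy-3,3''-biflavanone (2,3-cis in both rings), via dilithium bis-enolate 8 (not isolated)
Conditions: LiN(iPr)2, THF, −78 °C; then AcOH, THF, −78 °C
Reagents that add atoms: none
Why: Double enolisation removes both C3 stereocentres, and in each 4-oxido-2H-chromene ring the 2-aryl group should sit pseudoaxial (A(1,2) strain with the C3 substituent) and shield one face, so kinetic protonation of the enolates at −78 °C should come anti to the aryl group and leave the C3–C3'' bond cis to it at both centres, whichever C3 epimer of 7 is used.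

**Step 4**
Reactants: 9 (2R,3R,2''R,3''R)-5,7,5'',7''-tetrakis(benzyloxy)-4',4'''-dimethoxy-3,3''-biflavanone
Product: 10 (2R,3R,2''R,3''R)-5,7,5'',7''-tetrahydroxy-4',4'''-dimethoxy-3,3''-biflavanone (CNP0260837.5)
Conditions: H2 (1 atm), Pd/C, EtOAc/THF, 20 °C
Reagents that add atoms: none
Why: Hydrogenolysis of the four aryl benzyl ethers over Pd/C is neutral, so the ketones, the 4'-methoxy groups and the base-labile cis C2/C3 centres should stay untouched.

**Compound list**
1 | 5,7-dihydroxychromone | O=c1ccoc2cc(O)cc(O)c12 | starting material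
2 | benzyl bromide | BrCc1ccccc1 | starting material
3 | 5,7-bis(benzyloxy)chromone | O=c1ccoc2cc(OCc3ccccc3)cc(OCc3ccccc3)c12 | intermediate
4 | 4-methoxyphenylmagnesium bromide | COc1ccc([Mg]Br)cc1 | starting material
5 | chlorotrimethylsilane | C[Si](C)(C)Cl | starting material
6 | (2R)-5,7-bis(benzyloxy)-2-(4-methoxyphenyl)-4-(trimethylsilyloxy)-2H-chromene | COc1ccc([C@@H]2Oc3cc(OCc4ccccc4)cc(OCc4ccccc4)c3C(O[Si](C)(C)C)=C2)cc1 | intermediate
7 | (2R,3S,2''R,3''S)-5,7,5'',7''-tetrakis(benzyloxy)-4',4'''-dimethoxy-3,3''-biflavanone (trans,trans) | COc1ccc([C@@H]2Oc3cc(OCc4ccccc4)cc(OCc4ccccc4)c3C(=O)[C@H]2[C@@H]2C(=O)c3c(OCc4ccccc4)cc(OCc4ccccc4)cc3O[C@H]2c2ccc(OC)cc2)cc1 | intermediate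
8 | dilithium 3,3''-bi(2H-chromene)-4,4''-diolate derived from 7 (C3 and C3'' trigonal; C2 and C2'' spatially as in 7, which reads 2S,2''S under the changed priority order) | COc1ccc([C@@H]2Oc3cc(OCc4ccccc4)cc(OCc4ccccc4)c3C(O[Li])=C2C2=C(O[Li])c3c(OCc4ccccc4)cc(OCc4ccccc4)cc3O[C@H]2c2ccc(OC)cc2)cc1 | intermediate
9 | (2R,3R,2''R,3''R)-5,7,5'',7''-tetrakis(benzyloxy)-4',4'''-dimethoxy-3,3''-biflavanone (cis,cis) | COc1ccc([C@@H]2Oc3cc(OCc4ccccc4)cc(OCc4ccccc4)c3C(=O)[C@@H]2[C@H]2C(=O)c3c(OCc4ccccc4)cc(OCc4ccccc4)cc3O[C@H]2c2ccc(OC)cc2)cc1 | intermediate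
10 | (2R,3R,2''R,3''R)-5,7,5'',7''-tetrahydroxy-4',4'''-dimethoxy-3,3''-biflavanone (CNP0260837.5) | COc1ccc([C@@H]2Oc3cc(O)cc(O)c3C(=O)[C@@H]2[C@H]2C(=O)c3c(O)cc(O)cc3O[C@H]2c2ccc(OC)cc2)cc1 | target

**Total step count:** 4. **Longest linear sequence:** 4 steps (1 → 3 → 7 → 9 → 10).

**Steps most likely to fail**

Step 2 (key step). The enol silane 6 may hydrolyse during the solvent exchange. Oxidation may also take the two-electron path that dehydrogenates 6 to the flavone (aromatisation of ring C) instead of coupling C3 to C3''. Enantioface control may erode in the telescoped pot. The fallback sets out from 3 and comes back at 7; it separates the two events and makes the coupling intramolecular.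
- Addition of 4-methoxyphenylboronic acid to 3 with Pd(OCOCF3)2 and a t-BuPyOx ligand (enantiomer chosen for 2R) in ClCH2CH2Cl/H2O at 60 °C should give (2R)-5,7-bis(benzyloxy)-2-(4-methoxyphenyl)chroman-4-one F1.
- LiN(SiMe3)2 in THF at −78 °C followed by Me2SiCl2 (half an equivalent) should give the dimethylsilyl bis-enol ether F2, in which the two C3 carbons are held close.
- (NH4)2Ce(NO3)6 and NaHCO3 in MeCN at −20 °C should then close the C3–C3'' bond within the tether and shed the silicon bridge to give 7.

Step 3. Facial selectivity may be poor in one of the two protonations. The lithium enolate may also lose the ring C aryloxide by β-elimination, which opens the ring and loses the C2 configuration. Dimers of the wrong C3 configuration can be resubmitted, since all pass through 8. The fallback sets out from 7 and comes back at 10, bypassing 9.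
- Me3SiOSO2CF3 and Et3N in CH2Cl2 at 0 °C should convert 7 into the bis(trimethylsilyl enol ether) F3 without a free enolate.
- DDQ should oxidise this 1,4-disiloxydiene to the (E)-ene-dione F4 (C3=C3''), in which both 2-aryl groups lie on the same face of the alkene.
- H2 over Pd/C should add both hydrogens syn from the open face, which gives the cis,cis arrangement at C3 and C3'', and remove the four benzyl groups in the same operation to give 10.

Step 4. The benzylic O1–C2 bonds may be hydrogenolysed (ring opening to dihydrochalcone units), or the C4 carbonyls reduced, before all four benzyl groups are off. The fallback goes from 9 to 10 by a non-reductive cleavage and makes no new compound (F0): BCl3 with pentamethylbenzene as cation scavenger in CH2Cl2 at −78 °C should remove the aryl benzyl ethers by Lewis acid ionisation while the aryl methyl ethers stay.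

**Further compounds**
F1 | step 2 | (2R)-5,7-bis(benzyloxy)-2-(4-methoxyphenyl)chroman-4-one | COc1ccc([C@@H]2Oc3cc(OCc4ccccc4)cc(OCc4ccccc4)c3C(=O)C2)cc1
F2 | step 2 | dimethylsilyl bis-enol ether of F1, bis[(2R)-5,7-bis(benzyloxy)-2-(4-methoxyphenyl)-2H-chromen-4-yloxy]dimethylsilane | COc1ccc([C@@H]2Oc3cc(OCc4ccccc4)cc(OCc4ccccc4)c3C(O[Si](C)(C)OC3=C[C@H](c4ccc(OC)cc4)Oc4cc(OCc5ccccc5)cc(OCc5ccccc5)c34)=C2)cc1
F3 | step 3 | bis(trimethylsilyl enol ether) of 7 (C2 and C2'' spatially as in 7) | COc1ccc([C@@H]2Oc3cc(OCc4ccccc4)cc(OCc4ccccc4)c3C(O[Si](C)(C)C)=C2C2=C(O[Si](C)(C)C)c3c(OCc4ccccc4)cc(OCc4ccccc4)cc3O[C@H]2c2ccc(OC)cc2)cc1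
F4 | step 3 | (E)-5,7,5'',7''-tetrakis(benzyloxy)-4',4'''-dimethoxy-3,3''-bi(flavan-4-on-3-ylidene), C3=C3'' ene-dione (C2 and C2'' spatially as in 7) | COc1ccc([C@@H]2Oc3cc(OCc4ccccc4)cc(OCc4ccccc4)c3C(=O)/C2=C2/C(=O)c3c(OCc4ccccc4)cc(OCc4ccccc4)cc3O[C@H]2c2ccc(OC)cc2)cc1
F0 | step 4 | none | none
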